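**Retrosynthetic overview**
- The lactone ring is cut first. The C4–C4a bond and the lactone C–O bond are made in one operation from a prenylated trihydroxybenzophenone and a cinnamoyl unit held as an acyl azolium. This is a thioester-like stand-in for cinnamoyl-CoA, the natural C3 donor of 4-phenyl-dihydrocoumarins, and a chiral carbene fixes C4 as R.
- The prenyl group is removed next: C-prenylation of the benzophenone anion, the bench counterpart of the aromatic prenyltransferase.
- The benzophenone is cut at the aryl–CO bond to phloroglucinol and benzoyl chloride, giving the product that benzophenone synthase makes in the plant.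
- Ring order: both benzene rings are bought intact. The only ring built is the dihydropyranone ring (ring B), closed in the last step together with the stereocentre.

Assumption: the facial sense of the carbene with this untested nucleophile is taken from the open-face model in step 3 and has not been verified; it is checked on the first run by chiral HPLC and ECD, and the mirror-image precatalyst is used if the sense proves opposite.

**Step 1**
Reactants: 1 phloroglucinol (benzene-1,3,5-triol); 2 benzoyl chloride
Product: 3 (2,4,6-trihydroxyphenyl)(phenyl)methanone
Conditions: AlCl3 (3.5 equiv), PhNO2, 65 °C; ice/aq HCl quench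
Reagents that add atoms: none
Why: Friedel–Crafts acylation of a very electron-rich arene whose three ring positions are equivalent; the first benzoyl group deactivates the ring and chelates aluminium, so the reaction stops at mono-acylation.

**Step 2**
Reactants: 3 (2,4,6-trihydroxyphenyl)(phenyl)methanone; 4 1-bromo-3-methylbut-2-ene (prenyl bromide, 0.9 equiv)
Product: 5 [2,4,6-trihydroxy-3-(3-methylbut-2-en-1-yl)phenyl](phenyl)methanone
Conditions: KOH (1.0 equiv, 10 % aq), 0 °C to rt; chromatography, unreacted 3 recycled
Reagents that add atoms: none
Why: C-alkylation of an ambident phloroglucinol anion (biomimetic aromatic prenylation): in water the hydrogen-bonded phenolate oxygen is masked and the soft allylic bromide is attacked by one of the two equivalent free ring carbons, while sub-stoichiometric 4 limits bis-prenylation.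

**Step 3**
Reactants: 5 [2,4,6-trihydroxy-3-(3-methylbut-2-en-1-yl)phenyl](phenyl)methanone; 6 3-phenylprop-2-ynal (1.3 equiv)
Product: 9 (4R)-6-benzoyl-5,7-dihydroxy-8-(3-methylbut-2-en-1-yl)-4-phenyl-3,4-dihydro-2H-chromen-2-one, via cinnamoyl azolium 7 (not isolated), via ring-open acyl azolium 8 (not isolated)
Conditions: (5aR,10bS)-2-mesityl-5a,10b-dihydro-4H,6H-indeno[2,1-b][1,2,4]triazolo[4,3-d][1,4]oxazin-2-ium chloride (10 mol %), toluene, 4 Å MS, 40 °C, no added base
Reagents that add atoms: none
Why: Proposed new method: the carbene (freed by the chloride and traces of the phenolate of 5) adds to 6, and internal redox (propargylic Breslow intermediate, allenol, protonation) gives the E-cinnamoyl azolium 7; the para-hydroxyl of 5 (the most acidic one and the only one not chelated to the ketone) adds to the acyl carbon, and the hemiketal undergoes a Coates–Claisen [3,3] shift (equivalent in outcome to a Friedel–Crafts conjugate addition) onto C5, the only free ring carbon, on the face of the acyl azolium not covered by the indane wall of the (5aR,10bS) carbene, which the model assigns as C4 = R; tautomerization gives 8, whose para-oxygen then acylates to close ring B and release the carbene, under neutral conditions that leave the ortho-prenylphenol and the benzophenone untouched; the closest known reaction type is the chiral-carbene-catalysed Coates–Claisen annulation of ynals with kojic acids and 2-naphthol to 4-aryl dihydropyranones and dihydrocoumarins.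

**Compound list**
1 | phloroglucinol (benzene-1,3,5-triol) | Oc1cc(O)cc(O)c1 | starting material
2 | benzoyl chloride | O=C(Cl)c1ccccc1 | starting material
3 | (2,4,6-trihydroxyphenyl)(phenyl)methanone | O=C(c1ccccc1)c1c(O)cc(O)cc1O | intermediate
4 | 1-bromo-3-methylbut-2-ene (prenyl bromide) | CC(C)=CCBr | starting material
5 | [2,4,6-trihydroxy-3-(3-methylbut-2-en-1-yl)phenyl](phenyl)methanone | CC(C)=CCc1c(O)cc(O)c(C(=O)c2ccccc2)c1O | intermediate
6 | 3-phenylprop-2-ynal | O=CC#Cc1ccccc1 | starting material
7 | (5aR,10bS)-2-mesityl-1-[(2E)-3-phenylprop-2-enoyl]-5a,10b-dihydro-4H,6H-indeno[2,1-b][1,2,4]triazolo[4,3-d][1,4]oxazin-2-ium chloride (E-cinnamoyl group on the former carbene carbon) | O=C(/C=C/c1ccccc1)c1[n+](-c2c(C)cc(C)cc2C)nc2CO[C@@H]3Cc4ccccc4[C@@H]3n12.[Cl-] | intermediate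
8 | (5aR,10bS)-1-{(3R)-3-[3-benzoyl-2,4,6-trihydroxy-5-(3-methylbut-2-en-1-yl)phenyl]-3-phenylpropanoyl}-2-mesityl-5a,10b-dihydro-4H,6H-indeno[2,1-b][1,2,4]triazolo[4,3-d][1,4]oxazin-2-ium chloride | CC(C)=CCc1c(O)c([C@@H](c2ccccc2)CC(=O)c2[n+](-c3c(C)cc(C)cc3C)nc3CO[C@@H]4Cc5ccccc5[C@@H]4n23)c(O)c(C(=O)c2ccccc2)c1O.[Cl-] | intermediate
9 | (4R)-6-benzoyl-5,7-dihydroxy-8-(3-methylbut-2-en-1-yl)-4-phenyl-3,4-dihydro-2H-chromen-2-one | CC(C)=CCc1c(O)c(C(=O)c2ccccc2)c(O)c2c1OC(=O)C[C@@H]2c1ccccc1 | target

**Totals**
Total step count: 3 (compound 3 is also a catalog item; buying it would leave 2).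
Longest linear sequence: 3.

**Steps most likely to fail, with fallbacks**

Step 3 is the highest risk. The nucleophile is new for this catalysis, and O-acylation to the aryl cinnamate, the sense and level of induction, and closure onto an ortho instead of the para hydroxyl are all open; HMBC on the product settles the last point. The fallback sets out from 5 and brings in the cinnamoyl unit one oxidation level lower, activated as an iminium ion. Cinnamaldehyde, (R)-α,α-diphenylprolinol trimethylsilyl ether (20 mol %) and PhCO2H (20 mol %) in CH2Cl2 at room temperature give enantioselective Friedel–Crafts conjugate addition at C5 on the face left open by the diphenyl(silyloxy)methyl group. Hemiacetal closure onto the para-hydroxyl then gives the lactol (4R)-[2,5,7-trihydroxy-8-(3-methylbut-2-en-1-yl)-4-phenyl-3,4-dihydro-2H-chromen-6-yl](phenyl)methanone F1 as a mixture of C2 epimers. Ag2CO3 on Celite in toluene at 80 °C oxidizes the lactol carbon, and the sequence comes back to the route at 9.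

Step 2 is the second risk: a modest yield is expected, with O-prenyl and bis-C-prenyl by-products. The fallback sets out from 3 and delivers the prenyl group through oxygen. Pd(PPh3)4 (zerovalent palladium, 5 mol %) and tert-butyl 2-methylbut-3-en-2-yl carbonate in THF at 0 °C alkylate the most acidic, para hydroxyl to the tertiary allyl ether {2,6-dihydroxy-4-[(2-methylbut-3-en-2-yl)oxy]phenyl}(phenyl)methanone F2. Heating in toluene at 110 °C then brings about an aromatic Claisen rearrangement to the adjacent free ring carbon. The [3,3] shift inverts the allyl unit to the linear 3-methylbut-2-enyl group, and tautomerization returns the route at 5.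

Step 1 is the lowest risk: O-benzoylation, bis-acylation and tar are possible with AlCl3. The fallback sets out from 1 and uses a Houben–Hoesch reaction with benzonitrile (ZnCl2, HCl gas, Et2O, 0 °C). This precipitates the ketiminium salt (2,4,6-trihydroxyphenyl)(phenyl)methaniminium chloride F3, which cannot acylate twice. Boiling water hydrolyses it, and the route is rejoined at 3.

**Further compounds**
F1 | step 3 | (4R)-[2,5,7-trihydroxy-8-(3-methylbut-2-en-1-yl)-4-phenyl-3,4-dihydro-2H-chromen-6-yl](phenyl)methanone (C2 epimers) | CC(C)=CCc1c(O)c(C(=O)c2ccccc2)c(O)c2c1OC(O)C[C@@H]2c1ccccc1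
F2 | step 2 | {2,6-dihydroxy-4-[(2-methylbut-3-en-2-yl)oxy]phenyl}(phenyl)methanone | C=CC(C)(C)Oc1cc(O)c(C(=O)c2ccccc2)c(O)c1
F3 | step 1 | (2,4,6-trihydroxyphenyl)(phenyl)methaniminium chloride | [NH2+]=C(c1ccccc1)c1c(O)cc(O)cc1O.[Cl-]
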